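The constants are those of an exercise; what happens was integrated by code.

From larch to ash the step from E to L speeds up 32 times, and J stands at the end of a chain of such steps, so I ask how long that chain needs to deliver.

- larch: Q 0.20 mM; X 0.0400 mM; temperature −25 °C; time 4.0 s
- ash: Q 0.20 mM; X 0.0400 mM; temperature 5 °C; time 4.0 s

    Q ⇌ D (K1 = 0.206, k1 = 0.552 s⁻¹, Ea1 = 59.0 kJ mol⁻¹, ΔH1 = −19.0 kJ mol⁻¹)
    Q → E (k2 = 0.467 s⁻¹, Ea2 = 77.0 kJ mol⁻¹)
    E ⇌ G (K3 = 3.09, k3 = 0.150 s⁻¹, Ea3 = 68.0 kJ mol⁻¹, ΔH3 = −54.0 kJ mol⁻¹)
    E ⇌ L (K4 = 1.7, k4 = 0.475 s⁻¹, Ea4 = 66.0 kJ mol⁻¹, ΔH4 = −54.0 kJ mol⁻¹)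
    L → J (k5 = 3.59 s⁻¹, Ea5 = 63.0 kJ mol⁻¹)
    D → G (k6 = 0.771 s⁻¹, Ea6 = 68.0 kJ mol⁻¹)
    Q + X → Q.X (k7 = 681 M⁻¹ s⁻¹, Ea7 = 40.0 kJ mol⁻¹)
    (constants at 5 °C)

- the flask that comes out highest in amount of J, in percent of the Q charged, or "all alike" when all lie within 1.5 percentage points (larch / ash / all alike)
- J at the end, in percent of the Q charged, larch
- J at the end, in percent of the Q charged, ash

- all constants are for 5 °C and move with temperature by the activation energies and enthalpies

1. First I cool the constants. Each Arrhenius logarithm is proportional to its activation energy, so between these two temperatures a constant falls by the factor of E to L raised to the ratio of its activation energy to that of E to L. In larch that gives 0.00834 s⁻¹ for Q to E, 0.0151 s⁻¹ for E to L and 0.133 s⁻¹ for L to J.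

2. Next I look for the concentration that sets the order. In larch, Q leaves by its 3 routes at 0.0370 s⁻¹, and over 4.0 s that amounts to 0.148, so I hold Q at its charge.

3. With Q held, E grows with the time, L with its square and J with its cube. The share of J is then (time / clock)^3, where the clock is the cube root of 6 over the product of the constants of Q to E, E to L and L to J. For larch it is 71.0 s. I call this the chain clock, a measure of the chain's induction period: the time at which the bare cubic would reach the whole charge.

4. In larch 4.0 s is far shorter than the clock, so the cubic applies and gives 0.0179%.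

5. The weak link is that my cubic lets nothing leak. Q leaks as above, E leaves towards G and L, and L leaves towards J, which sums to 0.190 s⁻¹. The first correction to a cubic rise multiplies it by one minus that sum times the time over 4, so I commit to 0.0145% for larch.

6. For ash the clock is 1.96 s, shorter than 4.0 s. The cubic would claim 850% of the charge, which is impossible, so my hand reckoning stops there. It gives a direction, ash above larch, and no number.

The forecast names ash, with 0.015% for larch and 36% for ash, and calls the cold chain “in its early, cubic regime”.

In larch at 4.00 s, against a clock of 71.0 s, Q to E was still drawing on Q at 87.1%, with E at 2.99% and L at 0.0786%, and J reads 0.0149%. In ash at 2.00 s, against a clock of 1.96 s, J already stood at 15.0% with Q at 29.1%, and by 4.00 s Q was down to 10.0% and L held 2.43%, while J reads 36.3%, above larch.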